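## Retrosynthetic overview

- Target 16 comes from 15 by DDQ removal of the C2 PMB ether, and 15 from alcohol 14 by benzoylation of C3–OH.
- Feature used: the oxirane C1–O–C6 fused to the six-membered carbocycle, next to the C4=C5 alkene, with the C3 oxygen on the ring face opposite the oxirane oxygen. This array is the SN2' image of a C1 alkoxide, a C5=C6 alkene and a C3–C4 oxirane.
- Key disconnection: open C6–O, move the alkene back to C5=C6 and re-close the C3 oxygen onto C4. This gives epoxy alcohol 11; forward, a base-induced oxirane transposition relayed through the alkene.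
- 11 comes from diene 9 by β-face epoxidation of C3=C4. 9 comes from benzoic acid 1 through the microbial cis-dienediol 2 (sets C1 and C2), then ester, C2 PMB ether, reduction, C7 benzoate and C1 silyl ether.
- Ring order: the carbocycle comes intact from benzoic acid; the C3–C4 oxirane is made in step 7 and traded for the C1–C6 oxirane in step 9.

Key step: step 9

Remarks: pipoxide numbering is used throughout (C1 quaternary carbon, C2 to C6 round the ring, C7 the exocyclic CH2); α is the ring face of the C1 oxygen, β the face of C7. The dioxygenase mutant strain Cupriavidus necator B9 is assumed to be an accessible biocatalyst. The dienes 2 to 9 should be kept cold, dilute and free of acid, since they can aromatise or dimerise.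

## Route

Step 1
Reactants: 1 benzoic acid
Product: 2 (1S,2R)-1,2-dihydroxycyclohexa-3,5-diene-1-carboxylic acid
Conditions: Cupriavidus necator B9 (Ralstonia eutropha B9) whole cells, PhCO2Na feed, fructose, aqueous buffer medium, air, 30 °C, pH 7; then pH 3, cold EtOAc extraction
Reagents that add atoms: dioxygen, O=O
Why: The strain expresses benzoate 1,2-dioxygenase but lacks the diol dehydrogenase, so the enzymatic ipso,ortho cis-dihydroxylation of the arene should stop at the dienediol and set C1 and C2 together, cis and in the (1S,2R) series, under enzyme control.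

Step 2
Reactants: 2 (1S,2R)-1,2-dihydroxycyclohexa-3,5-diene-1-carboxylic acid
Product: 3 methyl (1S,2R)-1,2-dihydroxycyclohexa-3,5-diene-1-carboxylate
Conditions: Me3SiCHN2, MeOH/toluene, 0 °C
Reagents that add atoms: trimethylsilyldiazomethane, C[Si](C)(C)C=[N+]=[N-]
Why: O-methylation of the carboxylic acid by the diazoalkane (diazomethane-type esterification) runs without added acid, which would dehydrate the dienediol to a phenol, and touches no stereocentre.

Step 3
Reactants: 3 methyl (1S,2R)-1,2-dihydroxycyclohexa-3,5-diene-1-carboxylate; 4 4-methoxybenzyl chloride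
Product: 5 methyl (1S,2R)-1-hydroxy-2-(4-methoxybenzyloxy)cyclohexa-3,5-diene-1-carboxylate
Conditions: 4 (1.2 equiv), Ag2O (1.5 equiv), CH2Cl2, rt, dark
Reagents that add atoms: 4-methoxybenzyl chloride, COc1ccc(CCl)cc1
Why: Ag2O-assisted Williamson-type monoalkylation of a 1,2-diol should take place at the secondary allylic C2 hydroxyl, because the tertiary C1 hydroxyl is hindered and hydrogen-bonded to the ester carbonyl, and the near-neutral medium spares the dienediol.

Step 4
Reactants: 5 methyl (1S,2R)-1-hydroxy-2-(4-methoxybenzyloxy)cyclohexa-3,5-diene-1-carboxylate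
Product: 6 1-(hydroxymethyl)-6-(4-methoxybenzyloxy)cyclohexa-2,4-dien-1-ol (ring OH and PMB ether cis, configuration as in 5)
Conditions: LiAlH4, THF, 0 °C; H2O then aq. NaOH work-up
Reagents that add atoms: none
Why: LiAlH4 reduction of the ester to the primary alcohol changes only C7, since the diene is not conjugated to the ester and the PMB ether is inert to hydride.

Step 5
Reactants: 6 1-(hydroxymethyl)-6-(4-methoxybenzyloxy)cyclohexa-2,4-dien-1-ol; 7 benzoyl chloride
Product: 8 [1-hydroxy-2-(4-methoxybenzyloxy)cyclohexa-3,5-dien-1-yl]methyl benzoate (C1–OH and C2–OPMB cis, both α)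
Conditions: 7 (1.05 equiv), Et3N, DMAP (cat.), CH2Cl2, −20 °C
Reagents that add atoms: benzoyl chloride, O=C(Cl)c1ccccc1
Why: Acylation of the primary hydroxyl is far faster than that of the flanked tertiary C1 hydroxyl, so one equivalent of acid chloride under amine base should give the C7 monobenzoate (chemoselective esterification).

Step 6
Reactants: 8 [1-hydroxy-2-(4-methoxybenzyloxy)cyclohexa-3,5-dien-1-yl]methyl benzoate
Product: 9 [2-(4-methoxybenzyloxy)-1-(trimethylsilyloxy)cyclohexa-3,5-dien-1-yl]methyl benzoate
Conditions: 1-(trimethylsilyl)imidazole, CH2Cl2, rt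
Reagents that add atoms: 1-(trimethylsilyl)imidazole, C[Si](C)(C)n1ccnc1
Why: Neutral O-silylation by the N-silylimidazole caps the tertiary hydroxyl, which removes the hydrogen-bond donor that would steer a peracid to the α face and to the C5=C6 alkene.

Step 7
Reactants: 9 [2-(4-methoxybenzyloxy)-1-(trimethylsilyloxy)cyclohexa-3,5-dien-1-yl]methyl benzoate
Product: 10 [3,4-epoxy-2-(4-methoxybenzyloxy)-1-(trimethylsilyloxy)cyclohex-5-en-1-yl]methyl benzoate (β oxirane, anti to the α oxygens at C1 and C2)
Conditions: mCPBA (1.1 equiv), CH2Cl2/aq. NaHCO3, 0 °C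
Reagents that add atoms: 3-chloroperoxybenzoic acid, O=C(OO)c1cccc(Cl)c1
Why: Prilezhaev epoxidation should take the C3=C4 alkene, which adjoins the C2 methine and not the fully substituted C1, and should come from the β face because the allylic PMB ether and the silyl ether both lie on the α face, which sets C3 and C4 together; the buffer protects the vinyl oxirane and the remaining alkene is deactivated towards a second oxidation.

Step 8
Reactants: 10 [3,4-epoxy-2-(4-methoxybenzyloxy)-1-(trimethylsilyloxy)cyclohex-5-en-1-yl]methyl benzoate
Product: 11 [3,4-epoxy-1-hydroxy-2-(4-methoxybenzyloxy)cyclohex-5-en-1-yl]methyl benzoate (β oxirane; C1–OH and C2–OPMB α)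
Conditions: Bu4NF/AcOH (1:1), THF, 0 °C
Reagents that add atoms: none
Why: Fluoride desilylation cleaves the Si–O bond while the acetic acid buffer protonates the tertiary alkoxide at once, so neither the benzoate nor the vinyl oxirane should be disturbed before the key step.

Step 9
Reactants: 11 [3,4-epoxy-1-hydroxy-2-(4-methoxybenzyloxy)cyclohex-5-en-1-yl]methyl benzoate
Product: 14 2-O-(4-methoxybenzyl)-3-O-debenzoylpipoxide, via C1 potassium alkoxide 12 (not isolated), via C3 potassium alkoxide 13 (not isolated)
Conditions: KN(SiMe3)2 (1.05 equiv), 18-crown-6, THF (0.01 M), −78 → 0 °C; AcOH, −78 °C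
Reagents that add atoms: none
Why: Proposed new method: deprotonation gives tertiary alkoxide 12, whose C1–O bond lies over the α lobe of the C5=C6 π bond; O1 adds to C6 while the π electrons move to C4=C5 and expel the β-oriented C4–O bond of the old oxirane, an anti SN2' process that amounts to a vinylogous Payne rearrangement and gives secondary alkoxide 13. The closest known reactions are the base-mediated Payne equilibration of 2,3-epoxy alcohols and intramolecular SN2' openings of vinyl oxiranes by hydroxyl groups; the alkene-relayed version with a three-membered ring as product has no direct precedent. The new oxirane closes in the 3-exo-trig mode and C6 is the only new stereocentre: O1 is held on the α face by C1 and can reach only the α face of C6, so the oxirane ends cis to the C2 ether and anti to the retained β oxygen at C3. The step needs attack at C6 to win over the ordinary Payne shift, over 4-exo attack at C3 and over ester scrambling: the PMB ether removes the C2 nucleophile, attack at C3 would give a strained 6-oxabicyclo[3.1.1]heptene, and high dilution at low temperature should keep intermolecular benzoyl transfer slow while C7-to-C1 benzoyl migration stays reversible. The equilibrium should lie on the product side because a trisubstituted oxirane and a less hindered secondary allylic alkoxide replace a disubstituted oxirane and a crowded tertiary alkoxide; the cold AcOH quench fixes that composition.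

Step 10
Reactants: 14 2-O-(4-methoxybenzyl)-3-O-debenzoylpipoxide; 7 benzoyl chloride
Product: 15 2-O-(4-methoxybenzyl)pipoxide
Conditions: 7, Et3N, DMAP (cat.), CH2Cl2, 0 °C
Reagents that add atoms: benzoyl chloride, O=C(Cl)c1ccccc1
Why: DMAP-catalysed acylation of the only free hydroxyl, the secondary allylic C3–OH, goes with retention at C3 under basic conditions that the vinyl oxirane tolerates.

Step 11
Reactants: 15 2-O-(4-methoxybenzyl)pipoxide
Product: 16 (−)-pipoxide
Conditions: DDQ, CH2Cl2/pH 7 buffer (10:1), 0 °C → rt
Reagents that add atoms: none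
Why: Oxidative PMB cleavage by DDQ (benzylic hydride abstraction, then hydrolysis of the oxocarbenium ion) frees the C2 hydroxyl under neutral conditions that leave both benzoates, the alkene and the oxirane alone and offer no base to move the C3 benzoate.

## Compound list

1 | benzoic acid | O=C(O)c1ccccc1 | starting material
2 | (1S,2R)-1,2-dihydroxycyclohexa-3,5-diene-1-carboxylic acid | O=C(O)[C@]1(O)C=CC=C[C@H]1O | intermediate
3 | methyl (1S,2R)-1,2-dihydroxycyclohexa-3,5-diene-1-carboxylate | COC(=O)[C@]1(O)C=CC=C[C@H]1O | intermediate
4 | 4-methoxybenzyl chloride | COc1ccc(CCl)cc1 | starting material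
5 | methyl (1S,2R)-1-hydroxy-2-(4-methoxybenzyloxy)cyclohexa-3,5-diene-1-carboxylate | COC(=O)[C@]1(O)C=CC=C[C@H]1OCc1ccc(OC)cc1 | intermediate
6 | 1-(hydroxymethyl)-6-(4-methoxybenzyloxy)cyclohexa-2,4-dien-1-ol (ring OH and PMB ether cis) | OC[C@]1(O)C=CC=C[C@H]1OCc1ccc(OC)cc1 | intermediate
7 | benzoyl chloride | O=C(Cl)c1ccccc1 | starting material
8 | [1-hydroxy-2-(4-methoxybenzyloxy)cyclohexa-3,5-dien-1-yl]methyl benzoate (C1–OH and C2–OPMB cis) | O=C(OC[C@]1(O)C=CC=C[C@H]1OCc1ccc(OC)cc1)c1ccccc1 | intermediate
9 | [2-(4-methoxybenzyloxy)-1-(trimethylsilyloxy)cyclohexa-3,5-dien-1-yl]methyl benzoate | O=C(OC[C@]1(O[Si](C)(C)C)C=CC=C[C@H]1OCc1ccc(OC)cc1)c1ccccc1 | intermediate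
10 | [3,4-epoxy-2-(4-methoxybenzyloxy)-1-(trimethylsilyloxy)cyclohex-5-en-1-yl]methyl benzoate (β oxirane, α oxygens at C1 and C2) | O=C(OC[C@]1(O[Si](C)(C)C)C=C[C@@H]2O[C@@H]2[C@H]1OCc1ccc(OC)cc1)c1ccccc1 | intermediate
11 | [3,4-epoxy-1-hydroxy-2-(4-methoxybenzyloxy)cyclohex-5-en-1-yl]methyl benzoate (β oxirane, α oxygens at C1 and C2) | O=C(OC[C@]1(O)C=C[C@@H]2O[C@@H]2[C@H]1OCc1ccc(OC)cc1)c1ccccc1 | intermediate
12 | C1 potassium alkoxide of 11 (formed in the flask) | O=C(OC[C@]1([O-])C=C[C@@H]2O[C@@H]2[C@H]1OCc1ccc(OC)cc1)c1ccccc1.[K+] | intermediate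
13 | C3 potassium alkoxide of 14 (formed in the flask) | O=C(OC[C@]12O[C@H]1C=C[C@H]([O-])[C@H]2OCc1ccc(OC)cc1)c1ccccc1.[K+] | intermediate
14 | 2-O-(4-methoxybenzyl)-3-O-debenzoylpipoxide (α C1–C6 oxirane, α C2–OPMB, β C3–OH) | O=C(OC[C@]12O[C@H]1C=C[C@H](O)[C@H]2OCc1ccc(OC)cc1)c1ccccc1 | intermediate
15 | 2-O-(4-methoxybenzyl)pipoxide | O=C(OC[C@]12O[C@H]1C=C[C@H](OC(=O)c1ccccc1)[C@H]2OCc1ccc(OC)cc1)c1ccccc1 | intermediate
16 | (−)-pipoxide | O=C(OC[C@]12O[C@H]1C=C[C@H](OC(=O)c1ccccc1)[C@H]2O)c1ccccc1 | target

## Step count and risks

Total step count: 11. Longest linear sequence: 11 steps (1 to 16).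

Steps most likely to fail:

Step 9 (Proposed new method). The tertiary alkoxide may not add to C6 at a useful rate, the equilibrium may stay on the side of the starting oxirane, or benzoyl transfer from O7 to O1 or between molecules may outrun the rearrangement. The fallback closes the C1–C6 oxirane by known displacement chemistry. It sets out from diene 9.
- Dye-sensitised photooxygenation (O2, tetraphenylporphyrin, visible light, CH2Cl2, −20 °C) should add singlet oxygen across C3 and C6 in a [4+2] sense on the β face, anti to the two α oxygens, to give the C3,C6-endoperoxide F1.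
- Thiourea in MeOH should reduce the O–O bond to the 3β,6β-diol F2.
- Benzoyl chloride 7 with pyridine at −40 °C should acylate the C3 hydroxyl, since the C6 hydroxyl is shielded by the quaternary C1, to give the C3 benzoate F3.
- Ms2O/Et3N should convert the C6 hydroxyl into the C6 mesylate F4.
- Bu4NF in THF at 0 °C should remove the silyl group; the C1 alkoxide then displaces the β mesylate from the α face with inversion at C6, the classical oxirane closure of a trans hydroxy sulfonate.

This gives 15 directly, and the route is rejoined at step 11.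

Step 7. Facial or site selectivity of the peracid on the diene may be poor, since the β CH2OBz group at C1 partly screens the favoured face, or the vinyl oxirane may open under acid. The fallback changes from substrate control to catalyst control. It sets out from 9 and uses a Jacobsen–Katsuki epoxidation with the (salen)MnCl complex of trivalent manganese (salen = N,N'-bis(3,5-di-tert-butylsalicylidene)-1,2-cyclohexanediamine dianion), mCPBA and N-methylmorpholine N-oxide in CH2Cl2 at −78 °C. Cis-disubstituted conjugated alkenes are the preferred substrates of this catalyst, and the (R,R) and (S,S) forms would both be tried to find the one matched to β delivery at C3=C4. The fallback returns at 10 and makes no compound outside the list (none F0).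

Step 3. Alkylation may occur at the wrong oxygen or twice, or the dienediol may aromatise if the reaction is slow. The fallback uses a tin template in place of direct alkylation. It sets out from 3: Bu2SnO in MeOH at reflux should give the dibutylstannylene acetal F5, in which the secondary oxygen is the more nucleophilic one; 4 with CsF in DMF at rt, followed by an aqueous KF work-up, should then alkylate only C2–O. The fallback returns at 5.

Further compounds
F1 | step 9 | C3,C6-endoperoxide of 9 (peroxide bridge β, anti to the α oxygens at C1 and C2) | O=C(OC[C@]1(O[Si](C)(C)C)[C@H]2C=C[C@H](OO2)[C@H]1OCc1ccc(OC)cc1)c1ccccc1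
F2 | step 9 | 3β,6β-diol: [3,6-dihydroxy-2-(4-methoxybenzyloxy)-1-(trimethylsilyloxy)cyclohex-4-en-1-yl]methyl benzoate | O=C(OC[C@]1(O[Si](C)(C)C)[C@H](O)C=C[C@H](O)[C@H]1OCc1ccc(OC)cc1)c1ccccc1
F3 | step 9 | C3 benzoate of F2 | O=C(OC[C@]1(O[Si](C)(C)C)[C@H](O)C=C[C@H](OC(=O)c2ccccc2)[C@H]1OCc1ccc(OC)cc1)c1ccccc1
F4 | step 9 | C6 mesylate of F3 | O=C(OC[C@]1(O[Si](C)(C)C)[C@H](OS(C)(=O)=O)C=C[C@H](OC(=O)c2ccccc2)[C@H]1OCc1ccc(OC)cc1)c1ccccc1
F0 | step 7 | none | none
F5 | step 3 | dibutylstannylene acetal of 3 | COC(=O)[C@]1(O2)C=CC=C[C@H]1O[Sn]2(CCCC)CCCC
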